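## The problem

Compound 11 is a flavonol: a chromen-4-one (ring A fused to the pyranone ring C) carrying a 3,4-dimethoxyphenyl ring B at C2, a free hydroxyl at C3 and a 3-methylbut-2-enyl (prenyl) ether at O7. It has no stereocentre, so the task is one of connectivity and of keeping three kinds of oxygen apart: two methyl ethers, one prenyl ether and one free enolic hydroxyl. The C6–C3–C6 skeleton is most simply built as an open 1,3-diaryl-1,3-diketone, with ring C then closed through O1–C2 by the ring A phenol. The real difficulty is the C3 oxygen, which must be installed without harming the prenyl ether. The trisubstituted alkene of that ether is attacked by peracids and dioxiranes before the C2=C3 bond of a flavone; the ether is also lost or saturated on hydrogenolysis, ionises to an allyl cation in strong acid, and migrates to carbon on strong heating. This excludes late epoxidation of a flavone, benzyl protection, and hot or strongly acidic ring closures. The enabling feature is that, before O1–C2 is closed, C3 is the methylene carbon between the C2 and C4 carbonyls; as its enolate it is the most nucleophilic carbon in the molecule and can take up an electrophilic oxygen that leaves an isolated alkene alone. Stereocentres formed on the way (C3 of the oxygenated diketone, C2 and C3 of the cyclic hemiketal) are transient and vanish when ring C becomes aromatic.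

## Retrosynthesis

**Disconnection 1, the O3–acyl bond (11 ⇒ 10).** The free C3 hydroxyl is traced back to its benzoate 10. The benzoate is the form in which the key step delivers the oxygen, and it is kept because an enol ester falls to carbonate-mediated methanolysis at room temperature. The prenyl ether, the methyl ethers and the pyranone are indifferent to those conditions. A benzyl or acetal group at O3 would have to leave by hydrogenolysis or acid, both of which endanger the prenyl ether. The forward step need only avoid long exposure of the flavonolate of 11 to base and air.

**Disconnection 2, the O1–C2 bond of ring C (10 ⇒ 8, through 9).** Opening ring C at O1–C2 gives the acyclic benzoyloxy diketone 8. Its ring A phenol and C2 carbonyl are placed for addition to the hemiketal 9 and loss of water. The neighbouring cuts either need temperatures the prenyl ether will not stand (C4–C4a by ring acylation) or give a ring C without the C3 oxygen (three bonds at once by carbonylation). Compound 8 has no ring C and is one oxygenation away from a plain diketone. The forward reaction must dehydrate 9 in a buffered carboxylic acid below 100 °C, too weakly acidic to ionise the allylic ether.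

**Disconnection 3, the C3–O bond (8 ⇒ 6 + 7).** This is the strategic cut. Removing the benzoyloxy group reveals diketone 6 and dibenzoyl peroxide 7. Making this bond after ring closure would require an epoxidising oxidant, and such an oxidant prefers the prenyl alkene. Making it earlier, on the acetophenone, would need a separate α-oxygenation and a harsher annulation. At the diketone stage C3 is doubly activated and reacts as an enolate with a peroxide that has no affinity for an unactivated alkene. The precursor 6 is a doubly activated diketone available in one step. The forward reaction must favour the enolate carbon over the phenol oxygen and stop after one oxygenation.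

**Disconnection 4, the C2–C3 bond (6 ⇒ 3 + 4, through 5).** The diketone is cut between the methylene carbon and the aroyl carbonyl, giving acetophenone 3 and acid chloride 4. Direct C-acylation of the pre-formed dilithium species 5 is preferred to the two-step ester formation and acyl migration because it saves a step and needs no heating. Both fragments are simple arenes. The forward step requires carbon rather than oxygen acylation, and enough base to absorb the more acidic product.

**Disconnection 5, the O7–CH2 bond (3 ⇒ 1 + 2).** The prenyl ether is cut to 2,4-dihydroxyacetophenone 1 and prenyl bromide 2, both commercial. Placing the prenyl group first means no later step has to distinguish O7 from O3. The forward alkylation must select the 4-hydroxyl over the 2-hydroxyl, which the hydrogen bond of the latter to the acetyl group provides.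

## Roads not taken

**Alternative 1:** The cut runs through C4–C4a and O1–C2 of ring C, with the O7–prenyl bond made afterwards.
- **Forward key step:** resorcinol A2 and the keto ester A3, ethyl 2-(benzyloxy)-3-(3,4-dimethoxyphenyl)-3-oxopropanoate, would be heated neat at about 240 °C without catalyst, a Mentzer-type pyrone synthesis. A3 expels its alkoxy group to give the acylketene A4, which acylates the ring of A2 next to a hydroxyl. That hydroxyl then condenses with the aryl ketone to close ring C, giving the flavone A1, 3-(benzyloxy)-2-(3,4-dimethoxyphenyl)-7-hydroxychromen-4-one.
- **Merits:** ring C and the C3 oxygen arrive together from the cheapest phenol, with no strong base and no peroxide. The only free hydroxyl of A1 is at C7, so prenylation to the ether A5 is unambiguous.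
- **Weak points:** the temperature forbids carrying the prenyl group. A2 is much less nucleophilic than the phloroglucinol-type phenols for which such thermal annulations work best, and coumarin formation competes. A3 must itself be made. Decisively, the benzyl ether of A5 has to be removed beside the prenyl ether: hydrogenolysis saturates or cleaves the allyl ether, and Lewis acids strong enough for the benzyl ether take the prenyl and methyl ethers as well.
- **Comparison:** in bond-forming economy for the oxygenated nucleus this road is at least as good as the chosen plan, and it handles no peroxide. The chosen plan offers conditions below 100 °C throughout and a C3 protecting group that comes with the oxygen and leaves under carbonate and methanol.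

**Alternative 2:** The cut removes C4 as carbon monoxide A9 and breaks C4a–C4, C4–C3 and O1–C2.
- **Forward key step:** the iodophenol A7, 2-iodo-5-(3-methylbut-2-enyloxy)phenol, would be combined with A9 and the aryl alkyne A8, 4-ethynyl-1,2-dimethoxybenzene, under PdCl2(PPh3)2 and diethylamine. Oxidative addition of the C–I bond of A7 to the zerovalent palladium formed in the flask, insertion of A9 and coupling with A8 give an aryl ynone. The phenol then closes onto it 6-endo to give the flavone A6, 2-(3,4-dimethoxyphenyl)-7-(3-methylbut-2-enyloxy)chromen-4-one.
- **Merits:** three bonds and ring C form in one mild, convergent step that tolerates the prenyl ether, and A8 is a simple purchasable alkyne. For the bare skeleton this is better than the chosen plan, which needs an acylation and a separate cyclodehydration.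
- **Weak points:** A6 has hydrogen at C3. The oxygen would have to be added afterwards with an epoxidising oxidant, which the prenyl alkene intercepts, or by C3 metalation, borylation and oxidation on a base-sensitive chromone. The 5-exo closure to an aurone competes, the toxic gas A9 is needed, and A7 requires a regioselective iodination.
- **Comparison:** the chosen plan is less elegant in skeleton assembly but places the oxygen while C3 is still an enolate carbon, which is the one point where chemoselectivity over the alkene is inherent.

**Alternative 3:** The cut is the C2–C1' bond between ring C and ring B.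
- **Forward key step:** the chromone A11, 3-(methoxymethoxy)-7-(3-methylbut-2-enyloxy)chromen-4-one, would be zincated at C2 with TMPZnCl·LiCl and coupled with the aryl iodide A12, 4-iodo-1,2-dimethoxybenzene, under Pd(OAc)2 and SPhos (Negishi coupling). The product is the protected flavonol A10, 2-(3,4-dimethoxyphenyl)-3-(methoxymethoxy)-7-(3-methylbut-2-enyloxy)chromen-4-one.
- **Merits:** ring B enters last, so A12 could be exchanged for any other aryl iodide, which is ideal for a series of ring B analogues; in that respect this road is superior to the chosen plan. The C3 oxygen is present before the coupling.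
- **Weak points:** A11 is not commercial. It has to be built over several steps from a 2-hydroxyacetophenone, and its C3 oxygen must still be introduced in the presence of the prenyl alkene, so the central problem is moved rather than solved. A chromone with a free C2 is open to ring cleavage by amide bases. The acetal at O3 of A10 must finally leave under acid, which the prenyl ether tolerates only narrowly.
- **Comparison:** for the single target the chosen plan is shorter, uses no transition metal and solves the oxygenation directly.

Key step: step 3

Remark: salts that differ from a numbered compound only by reversible loss of acidic protons are not numbered separately; the exception is the dilithium species 5, which is prepared beforehand as the actual nucleophile of step 2.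

## Route

Step 1
Reactants: 1 2,4-dihydroxyacetophenone; 2 1-bromo-3-methylbut-2-ene (prenyl bromide)
Product: 3 1-[2-hydroxy-4-(3-methylbut-2-enyloxy)phenyl]ethanone
Conditions: K2CO3 (1.1 equiv), acetone, reflux
Reagents that add atoms: none
Why: Williamson ether synthesis; the 2-hydroxyl is held in a hydrogen bond to the acetyl oxygen and is the less acidic one, so the 4-phenoxide forms and is alkylated selectively, and only a slight excess of 2 is used to suppress double alkylation.

Step 2
Reactants: 3 1-[2-hydroxy-4-(3-methylbut-2-enyloxy)phenyl]ethanone; 4 3,4-dimethoxybenzoyl chloride
Product: 6 1-(3,4-dimethoxyphenyl)-3-[2-hydroxy-4-(3-methylbut-2-enyloxy)phenyl]propane-1,3-dione, via dilithium enolate phenoxide 5 (not isolated)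
Conditions: LiN(SiMe3)2 (3.2 equiv), THF, −78 to −10 °C; then 4, −78 °C to rt; aq. NH4Cl
Reagents that add atoms: none
Why: Crossed Claisen-type C-acylation of a pre-formed ketone enolate; in the dilithium species 5 the enolate carbon is far more nucleophilic than the aggregated lithium phenoxide, so the acid chloride should be taken up at carbon. The third equivalent of base absorbs the more acidic diketone and prevents proton transfer from quenching unreacted 5.

Step 3
Reactants: 6 1-(3,4-dimethoxyphenyl)-3-[2-hydroxy-4-(3-methylbut-2-enyloxy)phenyl]propane-1,3-dione; 7 dibenzoyl peroxide
Product: 8 1-(3,4-dimethoxyphenyl)-3-[2-hydroxy-4-(3-methylbut-2-enyloxy)phenyl]-1,3-dioxopropan-2-yl benzoate (racemic)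
Conditions: K2CO3 (1.1 equiv), MeCN, 0 °C to rt, N2, dark
Reagents that add atoms: none
Why: K2CO3 deprotonates the enolised 1,3-diketone of 6, and the central carbon of the enolate attacks one oxygen of the weak O–O bond of 7 in a substitution at oxygen with benzoate as leaving group, so the C3–O bond forms and the new oxygen arrives as its benzoate. The closest known reaction type is the base-mediated α-benzoyloxylation of 1,3-dicarbonyl compounds with dibenzoyl peroxide. No ring is closed. The oxygenated carbon of 8 is a stereocentre only formally: it forms as a racemate, stays enolisable and is flattened in step 4, so no control is needed. The step requires reaction at the enolate carbon rather than at the phenol oxygen or ring A, a single oxygenation, and an untouched prenyl alkene. The first is secured because the diketone is more acidic than the hydrogen-bonded phenol and barely more than one equivalent of a weak base is used, so only the diketone is ionised. The second is secured by the lower nucleophilicity and greater hindrance of the enolate of 8 and by charging close to one equivalent of 7. The alkene is safe because the polar pathway needs an anionic carbon nucleophile, and the low temperature and exclusion of light keep homolysis of 7 negligible.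

Step 4
Reactants: 8 1-(3,4-dimethoxyphenyl)-3-[2-hydroxy-4-(3-methylbut-2-enyloxy)phenyl]-1,3-dioxopropan-2-yl benzoate
Product: 10 2-(3,4-dimethoxyphenyl)-7-(3-methylbut-2-enyloxy)-4-oxo-4H-chromen-3-yl benzoate, via cyclic hemiketal 9 (not isolated)
Conditions: NaOAc, AcOH, 90 °C
Reagents that add atoms: none
Why: Acid-catalysed cyclodehydration of an o-hydroxyaryl 1,3-diketone, the ring-closing step of classical flavone synthesis after a Baker–Venkataraman rearrangement; the ring A phenol adds to the C2 carbonyl (6-exo-trig) to give hemiketal 9, which loses water to the conjugated pyranone. The acetate buffer keeps the medium too weakly acidic to ionise the prenyl ether, and the temperature is far below that of an aryl prenyl ether Claisen rearrangement.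

Step 5
Reactants: 10 2-(3,4-dimethoxyphenyl)-7-(3-methylbut-2-enyloxy)-4-oxo-4H-chromen-3-yl benzoate
Product: 11 2-(3,4-dimethoxyphenyl)-3-hydroxy-7-(3-methylbut-2-enyloxy)-4H-chromen-4-one
Conditions: K2CO3 (2 equiv), MeOH–THF, rt, N2; then aq. citric acid
Reagents that add atoms: none
Why: Carbonate-mediated methanolysis (transesterification) of an enol ester; methoxide attacks the benzoate carbonyl and releases the stabilised flavonolate, which is protonated on work-up. The methyl and prenyl ethers are inert, and the inert atmosphere guards the flavonolate against base-promoted autoxidation.

## Compound list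

1 | 2,4-dihydroxyacetophenone | CC(=O)c1ccc(O)cc1O | starting material
2 | 1-bromo-3-methylbut-2-ene (prenyl bromide) | CC(C)=CCBr | starting material
3 | 1-[2-hydroxy-4-(3-methylbut-2-enyloxy)phenyl]ethanone | CC(=O)c1ccc(OCC=C(C)C)cc1O | intermediate
4 | 3,4-dimethoxybenzoyl chloride | COc1ccc(C(=O)Cl)cc1OC | starting material
5 | dilithium 2-(1-oxidoethenyl)-5-(3-methylbut-2-enyloxy)phenolate (enolate phenoxide of 3) | [Li+].[Li+].C=C([O-])c1ccc(OCC=C(C)C)cc1[O-] | intermediate
6 | 1-(3,4-dimethoxyphenyl)-3-[2-hydroxy-4-(3-methylbut-2-enyloxy)phenyl]propane-1,3-dione | COc1ccc(C(=O)CC(=O)c2ccc(OCC=C(C)C)cc2O)cc1OC | intermediate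
7 | dibenzoyl peroxide | O=C(OOC(=O)c1ccccc1)c1ccccc1 | starting material
8 | 1-(3,4-dimethoxyphenyl)-3-[2-hydroxy-4-(3-methylbut-2-enyloxy)phenyl]-1,3-dioxopropan-2-yl benzoate (racemic) | COc1ccc(C(=O)C(OC(=O)c2ccccc2)C(=O)c2ccc(OCC=C(C)C)cc2O)cc1OC | intermediate
9 | 2-(3,4-dimethoxyphenyl)-2-hydroxy-7-(3-methylbut-2-enyloxy)-4-oxochroman-3-yl benzoate (cyclic hemiketal, mixture of racemic diastereomers) | COc1ccc(C2(O)Oc3cc(OCC=C(C)C)ccc3C(=O)C2OC(=O)c2ccccc2)cc1OC | intermediate
10 | 2-(3,4-dimethoxyphenyl)-7-(3-methylbut-2-enyloxy)-4-oxo-4H-chromen-3-yl benzoate | COc1ccc(-c2oc3cc(OCC=C(C)C)ccc3c(=O)c2OC(=O)c2ccccc2)cc1OC | intermediate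
11 | 2-(3,4-dimethoxyphenyl)-3-hydroxy-7-(3-methylbut-2-enyloxy)-4H-chromen-4-one (CNP0167607.0) | COc1ccc(-c2oc3cc(OCC=C(C)C)ccc3c(=O)c2O)cc1OC | target

## Step count and risks

Total step count: 5. Longest linear sequence: 5 steps, from 1 to 11; compounds 2, 4 and 7 are purchased.

**Step 3 (key step).**
- **What may go wrong:** loss of chemoselectivity. Oxygenation may occur at the phenoxide or on ring A once more base than needed is present, a second oxygenation may occur at C3, or the prenyl group may be consumed by radical chains if the peroxide homolyses.
- **Fallback:** give up electrophilic oxygenation of the diketone and use the Algar–Flynn–Oyamada sequence. It sets out from 3. Claisen–Schmidt condensation with commercial 3,4-dimethoxybenzaldehyde (KOH, EtOH, rt) should give the chalcone (E)-3-(3,4-dimethoxyphenyl)-1-[2-hydroxy-4-(3-methylbut-2-enyloxy)phenyl]prop-2-en-1-one F1. Alkaline hydrogen peroxide (NaOH, MeOH, 0 °C to rt) then cyclises it oxidatively and returns to the route at 11. The nucleophilic hydroperoxide attacks only the enone, and with no substituent next to the ring A carbonyl on the other side, flavonol rather than aurone formation is expected.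

**Step 2.**
- **What may go wrong:** acylation at the phenoxide oxygen and double acylation of the product, caused by incomplete formation of 5 or local excess of 4.
- **Fallback:** the two-stage Baker–Venkataraman sequence, setting out from 3. Esterification with 4 (pyridine, cat. DMAP, CH2Cl2, 0 °C to rt) gives 2-acetyl-5-(3-methylbut-2-enyloxy)phenyl 3,4-dimethoxybenzoate F2. KOtBu in THF then moves the aroyl group from oxygen to carbon intramolecularly, returning to the route at 6.

**Step 4.**
- **What may go wrong:** sluggish dehydration of hemiketal 9, because the electron-withdrawing benzoyloxy group disfavours loss of water. Longer heating or stronger acid then causes loss or migration of the prenyl group.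
- **Fallback:** accept the loss instead of fighting it. Setting out from 8, closure with H2SO4 in AcOH at 60 °C, in which the prenyl cation is captured by the solvent, should give 2-(3,4-dimethoxyphenyl)-7-hydroxy-4-oxo-4H-chromen-3-yl benzoate F3. Its only free hydroxyl is at C7, because the benzoate still masks O3, so alkylation with 2 (K2CO3, acetone, reflux) is unambiguous and returns to the route at 10.

## Further compounds

F1 | step 3 | (E)-3-(3,4-dimethoxyphenyl)-1-[2-hydroxy-4-(3-methylbut-2-enyloxy)phenyl]prop-2-en-1-one | COc1ccc(/C=C/C(=O)c2ccc(OCC=C(C)C)cc2O)cc1OC
F2 | step 2 | 2-acetyl-5-(3-methylbut-2-enyloxy)phenyl 3,4-dimethoxybenzoate | COc1ccc(C(=O)Oc2cc(OCC=C(C)C)ccc2C(C)=O)cc1OC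
F3 | step 4 | 2-(3,4-dimethoxyphenyl)-7-hydroxy-4-oxo-4H-chromen-3-yl benzoate | COc1ccc(-c2oc3cc(O)ccc3c(=O)c2OC(=O)c2ccccc2)cc1OC
A1 | alternative 1 | 3-(benzyloxy)-2-(3,4-dimethoxyphenyl)-7-hydroxychromen-4-one | COc1ccc(-c2oc3cc(O)ccc3c(=O)c2OCc2ccccc2)cc1OC
A2 | alternative 1 | resorcinol | Oc1cccc(O)c1
A3 | alternative 1 | ethyl 2-(benzyloxy)-3-(3,4-dimethoxyphenyl)-3-oxopropanoate | CCOC(=O)C(OCc1ccccc1)C(=O)c1ccc(OC)c(OC)c1
A4 | alternative 1 | 2-(benzyloxy)-3-(3,4-dimethoxyphenyl)-3-oxoprop-1-en-1-one (acylketene) | O=C=C(OCc1ccccc1)C(=O)c1ccc(OC)c(OC)c1
A5 | alternative 1 | 3-(benzyloxy)-2-(3,4-dimethoxyphenyl)-7-(3-methylbut-2-enyloxy)chromen-4-one | COc1ccc(-c2oc3cc(OCC=C(C)C)ccc3c(=O)c2OCc2ccccc2)cc1OC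
A6 | alternative 2 | 2-(3,4-dimethoxyphenyl)-7-(3-methylbut-2-enyloxy)chromen-4-one | COc1ccc(-c2cc(=O)c3ccc(OCC=C(C)C)cc3o2)cc1OC
A7 | alternative 2 | 2-iodo-5-(3-methylbut-2-enyloxy)phenol | CC(C)=CCOc1ccc(I)c(O)c1
A8 | alternative 2 | 4-ethynyl-1,2-dimethoxybenzene | C#Cc1ccc(OC)c(OC)c1
A9 | alternative 2 | carbon monoxide | [C-]#[O+]
A10 | alternative 3 | 2-(3,4-dimethoxyphenyl)-3-(methoxymethoxy)-7-(3-methylbut-2-enyloxy)chromen-4-one | COCOc1c(-c2ccc(OC)c(OC)c2)oc2cc(OCC=C(C)C)ccc2c1=O
A11 | alternative 3 | 3-(methoxymethoxy)-7-(3-methylbut-2-enyloxy)chromen-4-one | COCOc1coc2cc(OCC=C(C)C)ccc2c1=O
A12 | alternative 3 | 4-iodo-1,2-dimethoxybenzene | COc1ccc(I)cc1OC
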